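**Retrosynthetic overview**

1. Target 20 comes from the bis(benzyl ether) 19 by hydrogenolysis; ring B is already complete in 19.
2. The strategy rests on ring B: a benzene-1,4-diol with free hydroxyls at C2' and C5', hydrogens at C3', C4' and C6', and ring A at C1' as its only carbon substituent. Cutting C2'–C3' unfolds it to the 2-aryl-4-hydroxy-4-vinylcyclobutenone 16 (thermal four-to-six ring expansion).
3. 16 comes from vinylmagnesium bromide and the arylcyclobutenedione 14; 14 comes from the aryllithium of iodide 8 and diisopropyl squarate, followed by hydride reduction and a double acid-induced carbonyl transposition.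
4. Iodide 8 comes from sparassol by O-benzylation, lateral alkylation with 3-(benzyloxy)benzyl bromide (forms the CH2–CH2 bridge to ring C), saponification and iododecarboxylation; the ester carbon marks C4 of ring A, the later biaryl carbon.
5. Ring order: rings A and C are bought, the four-membered ring is supplied by the squarate, and ring B is formed last.

Key step: step 8

Assumption: sparassol is taken as a catalogue compound; cyclobutenones 11 and 16 are racemic, and their single stereocentre disappears in step 8, so the achiral target needs no stereocontrol.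

Abbreviation used in names: Ar = 2-(benzyloxy)-6-{2-[3-(benzyloxy)phenyl]ethyl}-4-methoxyphenyl.

**Step 1**
Reactants: 1 sparassol (methyl 2-hydroxy-4-methoxy-6-methylbenzoate); 2 benzyl bromide
Product: 3 methyl 2-(benzyloxy)-4-methoxy-6-methylbenzoate
Conditions: BnBr, K2CO3, DMF, 60 °C
Reagents that add atoms: benzyl bromide, BrCc1ccccc1
Why: Williamson etherification of the only free phenol; warming in DMF overcomes its hydrogen bond to the ester.

**Step 2**
Reactants: 3 methyl 2-(benzyloxy)-4-methoxy-6-methylbenzoate; 4 3-(benzyloxy)benzyl bromide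
Product: 6 methyl 2-(benzyloxy)-6-{2-[3-(benzyloxy)phenyl]ethyl}-4-methoxybenzoate, via lithiated toluate 5 (not isolated)
Conditions: LDA (commercial solution), THF, −78 °C; then 4, −78 to −40 °C
Reagents that add atoms: 3-(benzyloxy)benzyl bromide, BrCc1cccc(OCc2ccccc2)c1
Why: Lateral lithiation of the ortho-toluate methyl group (the anion is an ester-stabilised dienolate, more acidic than the benzyl ether CH2) followed by SN2 alkylation with a reactive benzylic bromide.

**Step 3**
Reactants: 6 methyl 2-(benzyloxy)-6-{2-[3-(benzyloxy)phenyl]ethyl}-4-methoxybenzoate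
Product: 7 2-(benzyloxy)-6-{2-[3-(benzyloxy)phenyl]ethyl}-4-methoxybenzoic acid
Conditions: KOH, DMSO/H2O, 100 °C; then aq. HCl
Reagents that add atoms: potassium hydroxide, [K+].[OH-]
Why: Saponification of a di-ortho-substituted methyl benzoate needs the poorly solvated hydroxide in hot DMSO; the benzyl and methyl ethers are inert to base.

**Step 4**
Reactants: 7 2-(benzyloxy)-6-{2-[3-(benzyloxy)phenyl]ethyl}-4-methoxybenzoic acid
Product: 8 1-(benzyloxy)-3-{2-[3-(benzyloxy)phenyl]ethyl}-2-iodo-5-methoxybenzene
Conditions: I2, K3PO4, MeCN, 100 °C (sealed tube)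
Reagents that add atoms: iodine, II
Why: Transition-metal-free ipso-iododecarboxylation of an electron-rich ortho-alkoxybenzoate; the carboxylate-bearing carbon, ortho and para to the two ether oxygens, is the most nucleophilic site, so iodine should enter exactly where the carboxyl leaves.

**Step 5**
Reactants: 8 1-(benzyloxy)-3-{2-[3-(benzyloxy)phenyl]ethyl}-2-iodo-5-methoxybenzene; 9 diisopropyl squarate
Product: 11 rac-4-Ar-4-hydroxy-2,3-diisopropoxycyclobut-2-en-1-one, via aryllithium 10 (not isolated)
Conditions: n-BuLi, THF, −78 °C; cannulate into 9, THF, −78 °C; aq. NH4Cl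
Reagents that add atoms: diisopropyl squarate, CC(C)OC1=C(OC(C)C)C(=O)C1=O
Why: Iodine–lithium exchange at −78 °C is faster than benzylic deprotonation, and the aryllithium adds 1,2 to one of the two equivalent squarate carbonyls; the new carbinol centre is formed as a racemate.

**Step 6**
Reactants: 11 rac-4-Ar-4-hydroxy-2,3-diisopropoxycyclobut-2-en-1-one
Product: 14 3-Ar-cyclobut-3-ene-1,2-dione, via cyclobutenediol 12 (not isolated), via hydroxy enone 13 (not isolated)
Conditions: i-Bu2AlH (2.2 equiv), THF, −78 °C; then conc. HCl, CH2Cl2, 0 °C to rt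
Reagents that add atoms: water, O
Why: 1,2-Reduction of the vinylogous ester carbonyl gives diol 12, and acid then carries out two Stork–Danheiser-type transpositions (ionisation of each carbinol to an isopropoxy-stabilised allyl cation, hydration, loss of propan-2-ol); this is the same ionisation–hydration that converts squarate adducts into cyclobutenediones and the reduced squarate into the semisquarate.

**Step 7**
Reactants: 14 3-Ar-cyclobut-3-ene-1,2-dione; 15 vinylmagnesium bromide
Product: 16 rac-2-Ar-4-hydroxy-4-vinylcyclobut-2-en-1-one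
Conditions: CH2=CHMgBr, THF, −78 °C; aq. NH4Cl
Reagents that add atoms: vinylmagnesium bromide, C=C[Mg]Br
Why: Grignard 1,2-addition to the strained dione is expected at the carbonyl next to the CH carbon, because the di-ortho-substituted aryl group shields the other one; the carbinol centre forms as a racemate, and the regioisomeric adduct would give the same hydroquinone in step 8.

**Step 8**
Reactants: 16 rac-2-Ar-4-hydroxy-4-vinylcyclobut-2-en-1-one
Product: 19 2-Ar-benzene-1,4-diol, via dienylketene 17 (not isolated), via cyclohexadienone 18 (not isolated)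
Conditions: degassed p-xylene, 130 °C, Ar
Reagents that add atoms: none
Why: Heat opens the cyclobutenone by conrotatory 4π electrocyclic cleavage of the C1–C4 bond to dienylketene 17, whose ketene carbon then bonds to the terminal vinyl carbon in a thermal disrotatory 6π electrocyclisation. This closes the six-membered ring B by forming C2'–C3' and gives dienone 18, which enolises to the aromatic hydroquinone. The closest known reaction type is the Moore rearrangement of 4-alkenyl-4-hydroxycyclobutenones to hydroquinones. No stereocentre is created, and the carbinol centre of 16 is destroyed. The step needs torquoselectivity, that is outward rotation of the hydroxyl so that the vinyl group turns inward toward the ketene; this is secured by the donor character of the hydroxyl on C4. Both ring B oxygens emerge as free hydroxyls, so no ether on ring B has to be told apart from the ring A methoxyl.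

**Step 9**
Reactants: 19 2-Ar-benzene-1,4-diol
Product: 20 2-{2-hydroxy-6-[2-(3-hydroxyphenyl)ethyl]-4-methoxyphenyl}benzene-1,4-diol (target)
Conditions: H2 (1 atm), 10% Pd/C, EtOAc/MeOH, rt
Reagents that add atoms: none
Why: Hydrogenolysis of the two benzyl aryl ethers over palladium on carbon; the methyl ether, the saturated bridge and the hydroquinone are unaffected, and the reducing medium protects the hydroquinone from oxidation.

**Compound list**

1 | sparassol (methyl 2-hydroxy-4-methoxy-6-methylbenzoate) | COC(=O)c1c(C)cc(OC)cc1O | starting material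
2 | benzyl bromide | BrCc1ccccc1 | starting material
3 | methyl 2-(benzyloxy)-4-methoxy-6-methylbenzoate | COC(=O)c1c(C)cc(OC)cc1OCc1ccccc1 | intermediate
4 | 3-(benzyloxy)benzyl bromide | BrCc1cccc(OCc2ccccc2)c1 | starting material
5 | lithiated toluate of 3 (benzylic lithium, not isolated) | COC(=O)c1c(C[Li])cc(OC)cc1OCc1ccccc1 | intermediate
6 | methyl 2-(benzyloxy)-6-{2-[3-(benzyloxy)phenyl]ethyl}-4-methoxybenzoate | COC(=O)c1c(CCc2cccc(OCc3ccccc3)c2)cc(OC)cc1OCc1ccccc1 | intermediate
7 | 2-(benzyloxy)-6-{2-[3-(benzyloxy)phenyl]ethyl}-4-methoxybenzoic acid | OC(=O)c1c(CCc2cccc(OCc3ccccc3)c2)cc(OC)cc1OCc1ccccc1 | intermediate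
8 | 1-(benzyloxy)-3-{2-[3-(benzyloxy)phenyl]ethyl}-2-iodo-5-methoxybenzene | COc1cc(CCc2cccc(OCc3ccccc3)c2)c(I)c(OCc2ccccc2)c1 | intermediate
9 | diisopropyl squarate | CC(C)OC1=C(OC(C)C)C(=O)C1=O | starting material
10 | aryllithium Ar–Li (not isolated) | COc1cc(CCc2cccc(OCc3ccccc3)c2)c([Li])c(OCc2ccccc2)c1 | intermediate
11 | rac-4-Ar-4-hydroxy-2,3-diisopropoxycyclobut-2-en-1-one (one enantiomer drawn) | CC(C)OC1=C(OC(C)C)[C@@](O)(c2c(OCc3ccccc3)cc(OC)cc2CCc2cccc(OCc3ccccc3)c2)C1=O | intermediate
12 | 1-Ar-3,4-diisopropoxycyclobut-3-ene-1,2-diol (cis/trans mixture, racemic, configuration not assigned, not isolated) | CC(C)OC1=C(OC(C)C)C(O)(c2c(OCc3ccccc3)cc(OC)cc2CCc2cccc(OCc3ccccc3)c2)C1O | intermediate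
13 | rac-3-Ar-4-hydroxy-2-isopropoxycyclobut-2-en-1-one (not isolated) | CC(C)OC1=C(c2c(OCc3ccccc3)cc(OC)cc2CCc2cccc(OCc3ccccc3)c2)C(O)C1=O | intermediate
14 | 3-Ar-cyclobut-3-ene-1,2-dione | O=C1C=C(c2c(OCc3ccccc3)cc(OC)cc2CCc2cccc(OCc3ccccc3)c2)C1=O | intermediate
15 | vinylmagnesium bromide | C=C[Mg]Br | starting material
16 | rac-2-Ar-4-hydroxy-4-vinylcyclobut-2-en-1-one (one enantiomer drawn) | C=C[C@]1(O)C=C(c2c(OCc3ccccc3)cc(OC)cc2CCc2cccc(OCc3ccccc3)c2)C1=O | intermediate
17 | (3E)-2-Ar-4-hydroxyhexa-1,3,5-trien-1-one (dienylketene, vinyl cis to the ketene-bearing carbon, not isolated) | O=C=C(c1c(OCc2ccccc2)cc(OC)cc1CCc1cccc(OCc2ccccc2)c1)/C=C(\C=C)O | intermediate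
18 | 2-Ar-4-hydroxycyclohexa-2,4-dien-1-one (not isolated) | O=C1CC=C(O)C=C1c1c(OCc2ccccc2)cc(OC)cc1CCc1cccc(OCc2ccccc2)c1 | intermediate
19 | 2-Ar-benzene-1,4-diol | COc1cc(OCc2ccccc2)c(-c2cc(O)ccc2O)c(CCc2cccc(OCc3ccccc3)c2)c1 | intermediate
20 | 2-{2-hydroxy-6-[2-(3-hydroxyphenyl)ethyl]-4-methoxyphenyl}benzene-1,4-diol | COc1cc(O)c(-c2cc(O)ccc2O)c(CCc2cccc(O)c2)c1 | target

**Step count**

Total steps: 9. Longest linear sequence: 9 (1 to 20).

**Steps most likely to fail**

Step 8. The hydroxyl may rotate inward, so that the ketene is captured by oxygen instead of by the vinyl group. The ketene may also oligomerise, or the unprotected electron-rich hydroquinone may be oxidised at the reaction temperature. The fallback replaces the ring construction by a biaryl coupling and sets out from iodide 8. Suzuki–Miyaura coupling of 8 with commercial 2,5-dimethoxyphenylboronic acid (Pd(OAc)2, SPhos, K3PO4, toluene/H2O, 100 °C) should give 2-Ar-1,4-dimethoxybenzene F1. Oxidative demethylation of the para-dimethoxy ring with (NH4)2Ce(NO3)6 in MeCN/H2O at 0 °C should give 2-Ar-1,4-benzoquinone F2. Hydrogenation over 10% Pd/C then reduces the quinone and cleaves both benzyl ethers, so the fallback comes back to the route at target 20.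

Step 6. The second transposition may stall at the hydroxy enone stage, the strongly stabilised aryl carbinol cation may be diverted (chloride capture, decomposition), or the hydride may over-reduce. The fallback sets out from 11 and fixes the order of events with a monoacetal. Conc. HCl in CH2Cl2 converts 11 by the standard squarate-adduct hydrolysis into 3-Ar-4-isopropoxycyclobut-3-ene-1,2-dione F3. The more electrophilic carbonyl, next to the isopropoxy carbon, is protected with 1,2-bis(trimethylsilyloxy)ethane and catalytic TMSOTf as 2-Ar-1-isopropoxy-5,8-dioxaspiro[3.4]oct-1-en-3-one F4. Reduction of the remaining vinylogous ester carbonyl with i-Bu2AlH gives the allylic alcohol 2-Ar-1-isopropoxy-5,8-dioxaspiro[3.4]oct-1-en-3-ol F5. Aqueous HCl then effects the allylic transposition and acetal hydrolysis and returns to the route at 14.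

Step 4. Electrophilic iodination of the activated ring positions may compete with ipso attack, or decarboxylation may remain incomplete. The fallback sets out from acid 7 and replaces the carboxyl by nitrogen first. Diphenylphosphoryl azide and Et3N in t-BuOH at 85 °C give the acyl azide F6, which rearranges (Curtius) to the isocyanate F7; this is trapped as the tert-butyl carbamate F8. Trifluoroacetic acid in CH2Cl2 liberates the aniline F9. Diazotisation with NaNO2 and p-toluenesulfonic acid in MeCN/H2O gives the diazonium tosylate F10, which with KI should deliver iodide 8, where the fallback rejoins the route.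

**Further compounds**

F1 | step 8 | 2-Ar-1,4-dimethoxybenzene | COc1ccc(OC)c(-c2c(OCc3ccccc3)cc(OC)cc2CCc2cccc(OCc3ccccc3)c2)c1
F2 | step 8 | 2-Ar-1,4-benzoquinone | O=C1C=CC(=O)C(c2c(OCc3ccccc3)cc(OC)cc2CCc2cccc(OCc3ccccc3)c2)=C1
F3 | step 6 | 3-Ar-4-isopropoxycyclobut-3-ene-1,2-dione | CC(C)OC1=C(c2c(OCc3ccccc3)cc(OC)cc2CCc2cccc(OCc3ccccc3)c2)C(=O)C1=O
F4 | step 6 | 2-Ar-1-isopropoxy-5,8-dioxaspiro[3.4]oct-1-en-3-one | CC(C)OC1=C(c2c(OCc3ccccc3)cc(OC)cc2CCc2cccc(OCc3ccccc3)c2)C(=O)C12OCCO2
F5 | step 6 | rac-2-Ar-1-isopropoxy-5,8-dioxaspiro[3.4]oct-1-en-3-ol | CC(C)OC1=C(c2c(OCc3ccccc3)cc(OC)cc2CCc2cccc(OCc3ccccc3)c2)C(O)C12OCCO2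
F6 | step 4 | Ar-carbonyl azide | [N-]=[N+]=NC(=O)c1c(OCc2ccccc2)cc(OC)cc1CCc1cccc(OCc2ccccc2)c1
F7 | step 4 | Ar isocyanate | O=C=Nc1c(OCc2ccccc2)cc(OC)cc1CCc1cccc(OCc2ccccc2)c1
F8 | step 4 | tert-butyl N-Ar-carbamate | CC(C)(C)OC(=O)Nc1c(OCc2ccccc2)cc(OC)cc1CCc1cccc(OCc2ccccc2)c1
F9 | step 4 | Ar-amine (2-(benzyloxy)-6-{2-[3-(benzyloxy)phenyl]ethyl}-4-methoxyaniline) | Nc1c(OCc2ccccc2)cc(OC)cc1CCc1cccc(OCc2ccccc2)c1
F10 | step 4 | Ar-diazonium p-toluenesulfonate | N#[N+]c1c(OCc2ccccc2)cc(OC)cc1CCc1cccc(OCc2ccccc2)c1.Cc1ccc(S(=O)(=O)[O-])cc1
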